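# Total synthesis proposal for (7R,8R)-threo-syringylglycerol 8-O-4'-(sinapyl alcohol) ether (CNP0207964.2)

## Analysis of the target

Target 10 is an acyclic 8-O-4' neolignan made of two syringyl C6C3 units. Ring A (4-hydroxy-3,5-dimethoxyphenyl) carries the glycerol chain C7–C8–C9. The phenolic oxygen O4' of ring B (2,6-dimethoxyphenyl with an (E)-3-hydroxyprop-1-enyl chain C7'=C8'–C9' in the para position) is bound to C8.

No ring has to be closed. The only stereocentres are the neighbours C7 (benzylic carbinol) and C8 (secondary alkyl aryl ether). CIP analysis of the SMILES string gives R for both, which is the threo series (O7 and O8 syn in the zigzag ring A–C7–C8–C9).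

The C8–O4' bond is the hardest bond. O4' lies between two ortho methoxy groups and C8 is a secondary carbon between two oxygenated carbons, so a stereospecific displacement there has to compete with hindrance and elimination.

Three groups are sensitive:
- The p-hydroxybenzyl alcohol (O4–H, ring A, C7–OH) ionises to a quinone methide under acid or hot base and then loses the C7 configuration.
- The free phenol is easily oxidised.
- The cinnamyl alcohol on ring B rules out hydrogenolysis, strong acid and most oxidants late in the route.

The feature that invites the strategy is the position of H–C8 between C7 and C9. When C7 is a ketone conjugated with ring A and C9 is an ester, C8 is the methine of a 2-aryloxy-1,3-dicarbonyl unit and enolises freely. Its configuration is then erased and can be rewritten together with that of C7.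

A second feature is the dimeric make-up: both rings show the same 3,5-dimethoxy-4-oxygenated benzaldehyde pattern, each extended by a C2 unit. The skeleton is therefore cheap. The difficulty lies in three places: absolute and relative control at C7/C8, the hindered ether, and an end game that frees four hydroxyl groups without touching C7–O or the alkene.

## Retrosynthetic reasoning

**10 to 9.** The last operation is chosen so that the fragile p-hydroxybenzyl alcohol and the cinnamyl alcohol appear only at the very end. The C9–OH and C9'–OH carbinols are traced back to ethyl esters and O4–H to a pivalate. All three acyl groups fall to the same aluminium hydride, so reduction and deprotection are one step. No bond to C7 or C8 is touched.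

**9 to 8 (key disconnection).** The C7–H bond is cut and C7 is raised to the ketone. This removes the C7 stereocentre and makes C8 configurationally labile, so 8 is in effect free of stereochemical information. The forward reaction has to do three things at once:
- choose one face of the C7 ketone;
- choose one of the two rapidly interconverting C8 enantiomers;
- ignore the cinnamate, the esters and the aryl pivalate.

Cutting here separates bond construction from stereochemistry. Every bond of the skeleton may then be made by a reaction that has no stereocontrol at all.

**8 to 5 + 7.** The hindered C8–O4' bond is cut in the carbene sense: C8 is the electrophilic carbenoid carbon of diazo ketoester 5 and O4'–H is the phenol 7. An ionic displacement would ask a di-ortho-substituted phenoxide to attack a halogenated dicarbonyl carbon under base. The insertion runs under neutral conditions, and the first contact is made by an oxygen lone pair on a flat, highly electrophilic carbon. The configuration formed at C8 does not matter because it is labile.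

**5 to 2 + 3.** C7–C8 is cut as an aldol-type addition of diazoacetate 3 to aldehyde 2 through carbinol 4, which is oxidised in the same flask. The oxidation followed later by reduction at C7 is a deliberate redox detour. It costs no extra step and it makes the stereoconvergent key step possible.

**7 to 1 + 6, and 2 to 1.** C7'=C8' is cut by carbonyl olefination of 1 with ylide 6, and 2 is the O-pivalate of the same aldehyde 1. Both aromatic rings thus come from one commercial aldehyde, and the four remaining skeletal carbons come from the C2 reagents 3 and 6.

## Alternatives that were turned down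

**Alternative 1:** (the textbook route) cut C7–C8 as an auxiliary-controlled Evans syn-glycolate aldol. The dibutylboron Z-enolate of the (S)-valine-derived N-(aryloxyacetyl)oxazolidinone A1 would add to aldehyde 2 through a Zimmerman–Traxler chair to give the syn-aldol imide A2. The auxiliary would then be removed and the esters reduced.
- This step also forms one bond and sets both centres, and it is reliable.
- The chirality is carried by a stoichiometric auxiliary. It has to be attached to an aryloxyacetic acid that is itself two steps from 7, and it has to be cleaved again. About eight operations result instead of six.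
- The boron triflate and amine must be used in excess against a substrate full of Lewis-basic methoxy and ester oxygens.
- It is the route most chemists would draw first, so it is kept only as a fallback.

**Alternative 2:** cut C8–O4' in the ionic sense, with the diol from a Sharpless asymmetric dihydroxylation. The E-cinnamate A3 (the pivalate of 7) would be dihydroxylated with K2OsO2(OH)4/(DHQD)2PHAL/K3Fe(CN)6 to the threo diol A4. The more acidic hydroxyl next to the ester would be sulfonylated, and phenol 7 would displace the sulfonate.
- Syn addition to an E-alkene gives threo, and the single inversion at C8 converts it into the erythro ether A5, the wrong diastereomer.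
- Repair needs either the Z-alkene, a poor substrate class for this dihydroxylation, or a second inversion at C7. C7 is a benzylic centre on an oxygen-rich ring and tends to ionise rather than invert cleanly.
- The displacement sets a di-ortho-substituted phenoxide against a secondary sulfonate that bears an acidic alpha hydrogen, so elimination and epimerisation compete.

**Alternative 3:** the biomimetic cut of C8–O4' and C7–O at once. One-electron oxidation of sinapyl alcohol A6 (Ag2O or peroxidase/H2O2) gives two phenoxy radicals. Their 8–O–4' recombination gives quinone methide A7, and water adds to C7.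
- It is the shortest conceivable route: one precursor and one flask.
- C8 is set when two flat achiral radicals combine with no chiral element present, so the product is racemic.
- In the syringyl series 8–8' coupling competes strongly.
- Water adds to A7 on the face left open by the bulky 2,6-dimethoxyphenoxy group, which favours erythro.
- A7 offers no handle to correct either centre, so most of the material would be lost in separation and resolution.

Key step: step 5

Remark (assumption): the SMILES string is read as (7R,8R), threo. The (S,S)-catalyst in step 5 is assigned from the usual aryl ketone model (ring A next to the eta-6 arene ligand). Should the sense of induction prove opposite, the (R,R)-catalyst is used and nothing else changes.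

## Route

Step 1
Reactants: 1 syringaldehyde (4-hydroxy-3,5-dimethoxybenzaldehyde)
Product: 2 4-formyl-2,6-dimethoxyphenyl pivalate
Conditions: PivCl (1.2 equiv), Et3N (1.5 equiv), DMAP (5 mol %), CH2Cl2, 0 °C to rt
Reagents that add atoms: pivaloyl chloride, CC(C)(C)C(=O)Cl
Why: DMAP-catalysed O-acylation of an acidic phenol. The pivalate removes O4–H as a competing partner in step 4, lowers the donor power of ring A toward the later C7 ketone, resists DBU and formate, and is hydride-labile, so it needs no deprotection step of its own.

Step 2
Reactants: 2 4-formyl-2,6-dimethoxyphenyl pivalate; 3 ethyl diazoacetate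
Product: 5 ethyl 2-diazo-3-[3,5-dimethoxy-4-(pivaloyloxy)phenyl]-3-oxopropanoate, via beta-hydroxy-alpha-diazo ester 4 (not isolated)
Conditions: 3 (1.3 equiv), DBU (20 mol %), DMSO, rt; then IBX (2 equiv), DMSO, rt
Reagents that add atoms: none
Why: Base-catalysed aldol-type addition of the diazoacetate carbanion to the aldehyde forms C7–C8, and IBX in the same DMSO solution oxidises the secondary carbinol without touching the diazo group (one-pot diazoacetate addition and oxidation). The stereocentre of 4 is destroyed at once, so no control is needed.

Step 3
Reactants: 1 syringaldehyde; 6 ethyl (triphenylphosphoranylidene)acetate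
Product: 7 ethyl (E)-sinapate (ethyl (E)-3-(4-hydroxy-3,5-dimethoxyphenyl)prop-2-enoate)
Conditions: 6 (1.2 equiv), toluene, 90 °C
Reagents that add atoms: none
Why: Wittig olefination with a stabilised ylide, which tolerates the free phenol and should give the E-alkene; heating overcomes the partial proton transfer between the phenol and the ylide.

Step 4
Reactants: 5 ethyl 2-diazo-3-[3,5-dimethoxy-4-(pivaloyloxy)phenyl]-3-oxopropanoate; 7 ethyl (E)-sinapate
Product: 8 ethyl (2RS)-2-{4-[(E)-3-ethoxy-3-oxoprop-1-en-1-yl]-2,6-dimethoxyphenoxy}-3-[3,5-dimethoxy-4-(pivaloyloxy)phenyl]-3-oxopropanoate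
Conditions: Rh2(OAc)4 (1 mol %), 7 (1.2 equiv), dry toluene, 80 °C, slow addition of 5
Reagents that add atoms: none
Why: Rhodium carbenoid O–H insertion of a phenol into a 2-diazo-1,3-dicarbonyl compound: the phenolic oxygen attacks the acceptor/acceptor carbenoid and a proton shift in the oxonium ylide gives the ether. The conditions are neutral, so the di-ortho-substituted phenol need not act as a displacement nucleophile, and O–H capture should outrun cyclopropanation of the electron-poor cinnamate. The C8 configuration formed is irrelevant because it is labile.

Step 5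
Reactants: 8 racemic 2-aryloxy-3-oxo ester
Product: 9 ethyl (2S,3R)-2-{4-[(E)-3-ethoxy-3-oxoprop-1-en-1-yl]-2,6-dimethoxyphenoxy}-3-[3,5-dimethoxy-4-(pivaloyloxy)phenyl]-3-hydroxypropanoate
Conditions: RuCl[(S,S)-TsDPEN](p-cymene) (2 mol %), HCO2H/Et3N (5:2), CH2Cl2, 30 °C
Reagents that add atoms: none
Why: Noyori–Ikariya asymmetric transfer hydrogenation run as a dynamic kinetic resolution; the closest known reaction type is the syn-selective reduction of racemic aryl 2-alkoxy-3-oxo esters with the same catalyst family and hydrogen source. Formate converts the 16-electron ruthenium amide into the Ru–H/N–H species, which passes hydride to C7 and a proton to O7 through a six-membered outer-sphere transition state, and loss of CO2 makes the step irreversible. C7 is controlled by the catalyst: the CH–pi contact between the p-cymene ligand and ring A places ring A next to the arene, so the (S,S)-complex should deliver hydride to the Si face of C7=O and give 7R (3R in 9). C8 is controlled by selection between the two enantiomers of 8, which interconvert through the enol under Et3N much faster than either is reduced, because H–C8 is flanked by the aroyl group, the ester and the aryloxy oxygen. Only the enantiomer that can hold the C8–O4' bond antiperiplanar to the incoming hydride (polar Felkin–Anh arrangement), with the ester turned away from the sulfonamide, fits the favoured catalyst face, and it leads to the syn (threo) product 2S,3R. No ring is closed. The step needs selectivity for the ketone over the cinnamate, the two esters and the aryl pivalate; the bifunctional hydride requires a polar ketone C=O, and a beta-aryl acrylate with a donor ring is a poor hydride acceptor. The pivalate on O4 and the two meta methoxy groups keep ring A from deactivating the ketone, and both ortho positions of ring B are blocked by methoxy groups, so acid-induced benzofuran cyclisation of the aryloxy ketone cannot occur.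

Step 6
Reactants: 9 syn-hydroxy diester pivalate
Product: 10 (1R,2R)-1-(4-hydroxy-3,5-dimethoxyphenyl)-2-{4-[(E)-3-hydroxyprop-1-en-1-yl]-2,6-dimethoxyphenoxy}propane-1,3-diol (target)
Conditions: iBu2AlH (DIBAL-H, 10 equiv), toluene/CH2Cl2, −78 to 0 °C; aq. KNaC4H4O6 work-up
Reagents that add atoms: none
Why: Global hydride reduction: 1,2-selective reduction of the cinnamate and of the alpha-aryloxy ester to the primary alcohols, and reductive cleavage of the aryl pivalate by the same reagent. No bond to C7 or C8 is broken, so both centres are retained (C8 changes its descriptor from S to R only because C9 drops in CIP rank). The near-neutral tartrate work-up avoids the acid that would ionise the p-hydroxybenzyl alcohol.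

## Compound list

1 | syringaldehyde (4-hydroxy-3,5-dimethoxybenzaldehyde) | COc1cc(C=O)cc(OC)c1O | starting material
2 | 4-formyl-2,6-dimethoxyphenyl pivalate | COc1cc(C=O)cc(OC)c1OC(=O)C(C)(C)C | intermediate
3 | ethyl diazoacetate | CCOC(=O)C=[N+]=[N-] | starting material
4 | ethyl (3RS)-2-diazo-3-[3,5-dimethoxy-4-(pivaloyloxy)phenyl]-3-hydroxypropanoate | CCOC(=O)C(=[N+]=[N-])C(O)c1cc(OC)c(OC(=O)C(C)(C)C)c(OC)c1 | intermediate
5 | ethyl 2-diazo-3-[3,5-dimethoxy-4-(pivaloyloxy)phenyl]-3-oxopropanoate | CCOC(=O)C(=[N+]=[N-])C(=O)c1cc(OC)c(OC(=O)C(C)(C)C)c(OC)c1 | intermediate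
6 | ethyl (triphenylphosphoranylidene)acetate | CCOC(=O)C=P(c1ccccc1)(c1ccccc1)c1ccccc1 | starting material
7 | ethyl (E)-sinapate | CCOC(=O)/C=C/c1cc(OC)c(O)c(OC)c1 | intermediate
8 | ethyl (2RS)-2-{4-[(E)-3-ethoxy-3-oxoprop-1-en-1-yl]-2,6-dimethoxyphenoxy}-3-[3,5-dimethoxy-4-(pivaloyloxy)phenyl]-3-oxopropanoate | CCOC(=O)C(Oc1c(OC)cc(/C=C/C(=O)OCC)cc1OC)C(=O)c1cc(OC)c(OC(=O)C(C)(C)C)c(OC)c1 | intermediate
9 | ethyl (2S,3R)-2-{4-[(E)-3-ethoxy-3-oxoprop-1-en-1-yl]-2,6-dimethoxyphenoxy}-3-[3,5-dimethoxy-4-(pivaloyloxy)phenyl]-3-hydroxypropanoate | COc1cc([C@@H](O)[C@@H](C(=O)OCC)Oc2c(OC)cc(/C=C/C(=O)OCC)cc2OC)cc(OC)c1OC(=O)C(C)(C)C | intermediate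
10 | (1R,2R)-1-(4-hydroxy-3,5-dimethoxyphenyl)-2-{4-[(E)-3-hydroxyprop-1-en-1-yl]-2,6-dimethoxyphenoxy}propane-1,3-diol | COc1cc([C@@H](O)[C@@H](CO)Oc2c(OC)cc(/C=C/CO)cc2OC)cc(OC)c1O | target

## Step count and risk

Total step count: 6. Longest linear sequence: 5 (steps 1, 2, 4, 5, 6). Step 3 is the one-step side branch.

**Step 5 (key step).**
- The most likely failure is weak discrimination between the two C8 enantiomers (eroded syn selectivity) or slow hydride transfer. The 2,6-dimethoxyaryloxy group at C8 is much larger than the alkoxy groups for which this reaction type is established, and it may clash with the sulfonamide and arene of the catalyst. Partial formylation of the new carbinol is a minor side process.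
- The fallback gives up the dynamic resolution and sets both centres with a stoichiometric auxiliary by known Evans syn-glycolate aldol chemistry. It sets out from 7 and 2.
- Phenol 7 is O-alkylated with tert-butyl bromoacetate (K2CO3, acetone) to the tert-butyl aryloxyacetate F1, which is cleaved with CF3CO2H to the aryloxyacetic acid F2.
- F2 is coupled through its pivalic mixed anhydride with lithiated (S)-4-benzyloxazolidin-2-one to the imide F3.
- Enolisation with Bu2BOTf/iPr2NEt and addition to 2 at −78 °C should give the syn-aldol imide F4, with the (S)-auxiliary leading to 2S,3R.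
- Yb(OTf)3-catalysed ethanolysis of the imide comes back to the route at 9.

**Step 4.**
- The carbenoid may be diverted before the hindered, internally hydrogen-bonded phenol captures it. Possible diversions are Wolff rearrangement, carbene dimerisation, ylide formation at a methoxy oxygen, and insertion into traces of water.
- The fallback avoids diazo chemistry and builds C8–O4' first and C7–C8 second. It sets out from 7 and 2.
- Alkylation of 7 with ethyl bromoacetate (K2CO3, acetone) gives the ethyl aryloxyacetate F5.
- Its lithium enolate (LiN(iPr)2, THF, −78 °C) adds to 2 to give the racemic erythro/threo aldol mixture F6.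
- Dess–Martin periodinane oxidises the carbinol of F6, which comes back to the route at 8.

**Step 6.**
- Cleavage of the pivalate may be incomplete, because it is shielded by tert-butyl and two ortho methoxy groups.
- Once the aluminium phenoxide is free in a Lewis-acidic medium, ionisation of C7–O with hydride capture (benzylic deoxygenation) or epimerisation may occur on warming.
- The polar product may also be lost in the aluminium salts.
- The fallback separates reduction from deprotection and sets out from 9. iBu2AlH (about 5 equiv) at −78 °C reduces only the two ethyl esters and leaves the shielded ester, giving the triol pivalate F7.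
- The aryl ester of F7 is then removed without any Lewis acid by methanolysis (K2CO3, MeOH, rt), which comes back to the route at 10.

**Step 2.**
- The diazoacetate addition is reversible and may lie on the aldehyde side.
- DBU may start acyl transfer from the aryl pivalate to the alkoxide of 4 before the oxidant is added.
- The fallback reaches the same carbon skeleton by a 1,2-hydride shift instead of an oxidation and sets out from 2 and 3. NbCl5-catalysed Roskamp homologation (CH2Cl2, rt) gives the beta-keto ester F8.
- Regitz diazo transfer onto F8 with 4-acetamidobenzenesulfonyl azide and Et3N in MeCN comes back to the route at 5.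

## Further compounds

F1 | step 5 | tert-butyl 2-{4-[(E)-3-ethoxy-3-oxoprop-1-en-1-yl]-2,6-dimethoxyphenoxy}acetate | CCOC(=O)/C=C/c1cc(OC)c(OCC(=O)OC(C)(C)C)c(OC)c1
F2 | step 5 | 2-{4-[(E)-3-ethoxy-3-oxoprop-1-en-1-yl]-2,6-dimethoxyphenoxy}acetic acid | CCOC(=O)/C=C/c1cc(OC)c(OCC(=O)O)c(OC)c1
F3 | step 5 | ethyl (E)-3-(4-{2-[(4S)-4-benzyl-2-oxo-1,3-oxazolidin-3-yl]-2-oxoethoxy}-3,5-dimethoxyphenyl)prop-2-enoate | CCOC(=O)/C=C/c1cc(OC)c(OCC(=O)N2C(=O)OC[C@@H]2Cc2ccccc2)c(OC)c1
F4 | step 5 | (4S)-4-benzyl-3-[(2S,3R)-2-aryloxy-3-hydroxy-3-arylpropanoyl]-1,3-oxazolidin-2-one, aryloxy and aryl groups as in 9 | COc1cc([C@@H](O)[C@@H](C(=O)N2C(=O)OC[C@@H]2Cc2ccccc2)Oc2c(OC)cc(/C=C/C(=O)OCC)cc2OC)cc(OC)c1OC(=O)C(C)(C)C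
F5 | step 4 | ethyl 2-{4-[(E)-3-ethoxy-3-oxoprop-1-en-1-yl]-2,6-dimethoxyphenoxy}acetate | CCOC(=O)/C=C/c1cc(OC)c(OCC(=O)OCC)c(OC)c1
F6 | step 4 | ethyl 2-{4-[(E)-3-ethoxy-3-oxoprop-1-en-1-yl]-2,6-dimethoxyphenoxy}-3-[3,5-dimethoxy-4-(pivaloyloxy)phenyl]-3-hydroxypropanoate, racemic erythro/threo mixture | CCOC(=O)C(Oc1c(OC)cc(/C=C/C(=O)OCC)cc1OC)C(O)c1cc(OC)c(OC(=O)C(C)(C)C)c(OC)c1
F7 | step 6 | 4-[(1R,2R)-1,3-dihydroxy-2-{4-[(E)-3-hydroxyprop-1-en-1-yl]-2,6-dimethoxyphenoxy}propyl]-2,6-dimethoxyphenyl pivalate | COc1cc([C@@H](O)[C@@H](CO)Oc2c(OC)cc(/C=C/CO)cc2OC)cc(OC)c1OC(=O)C(C)(C)C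
F8 | step 2 | ethyl 3-[3,5-dimethoxy-4-(pivaloyloxy)phenyl]-3-oxopropanoate | CCOC(=O)CC(=O)c1cc(OC)c(OC(=O)C(C)(C)C)c(OC)c1
A1 | alternative 1 | ethyl (E)-3-(3,5-dimethoxy-4-{2-oxo-2-[(4S)-2-oxo-4-(propan-2-yl)-1,3-oxazolidin-3-yl]ethoxy}phenyl)prop-2-enoate | CCOC(=O)/C=C/c1cc(OC)c(OCC(=O)N2C(=O)OC[C@@H]2C(C)C)c(OC)c1
A2 | alternative 1 | (4S)-3-[(2S,3R)-2-aryloxy-3-hydroxy-3-arylpropanoyl]-4-(propan-2-yl)-1,3-oxazolidin-2-one, aryloxy and aryl groups as in 9 | COc1cc([C@@H](O)[C@@H](C(=O)N2C(=O)OC[C@@H]2C(C)C)Oc2c(OC)cc(/C=C/C(=O)OCC)cc2OC)cc(OC)c1OC(=O)C(C)(C)C
A3 | alternative 2 | ethyl (E)-3-[3,5-dimethoxy-4-(pivaloyloxy)phenyl]prop-2-enoate | CCOC(=O)/C=C/c1cc(OC)c(OC(=O)C(C)(C)C)c(OC)c1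
A4 | alternative 2 | ethyl (2S,3R)-3-[3,5-dimethoxy-4-(pivaloyloxy)phenyl]-2,3-dihydroxypropanoate | COc1cc([C@@H](O)[C@@H](C(=O)OCC)O)cc(OC)c1OC(=O)C(C)(C)C
A5 | alternative 2 | ethyl (2R,3R)-2-{4-[(E)-3-ethoxy-3-oxoprop-1-en-1-yl]-2,6-dimethoxyphenoxy}-3-[3,5-dimethoxy-4-(pivaloyloxy)phenyl]-3-hydroxypropanoate (erythro) | COc1cc([C@@H](O)[C@H](C(=O)OCC)Oc2c(OC)cc(/C=C/C(=O)OCC)cc2OC)cc(OC)c1OC(=O)C(C)(C)C
A6 | alternative 3 | sinapyl alcohol ((E)-4-(3-hydroxyprop-1-en-1-yl)-2,6-dimethoxyphenol) | COc1cc(/C=C/CO)cc(OC)c1O
A7 | alternative 3 | racemic 8-O-4' quinone methide, 4-(3-hydroxy-2-{4-[(E)-3-hydroxyprop-1-en-1-yl]-2,6-dimethoxyphenoxy}propylidene)-2,6-dimethoxycyclohexa-2,5-dien-1-one | COC1=CC(=CC(CO)Oc2c(OC)cc(/C=C/CO)cc2OC)C=C(OC)C1=O
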